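The data are calculated with constants of no real substance; scatter was added.

| setting | winter | spring | north | south | north-east | north-west |
|---|---|---|---|---|---|---|
| starting material | 0.10 M (fed, over 80 min) | 0.10 M (fed, over 80 min) | 0.10 M (fed, over 80 min) | 0.10 M (fed, over 80 min) | 0.10 M (fed, over 80 min) | 0.10 M (fed, over 80 min) |
| activator | 0.084 M | 0.58 M | 0.0600 M | 0.120 M | 0.250 M | 0.500 M |
| remark | run made earlier | run made earlier |  |  |  |  |
| time |  |  | 3.0 h | 3.0 h | 3.0 h | 3.0 h |

- winter (time / min: ring / %): 25.0: 1.3; 50.0: 9.7; 60.0: 12.2; 90.0: 20.7
- spring (time / min: ring / %): 8.00: 0.8; 15.0: 1.9; 40.0: 15.2; 90.0: 46.8

(standard deviation of a reading: 0.5 percentage points)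

- in percentages every species weighs as the starting material in it: one open dimer counts as two
- for ring the idle adduct is counted in
- candidate steps: starting material + activator -> activated form; activated form -> ring; starting material + activated form -> open dimer; activator + ring <-> idle adduct; 2 activator -> homo dimer
- the concentration of ring that is asked is that of its free form alone
- "hardly changes" means that all values lie within two and a half points (for a concentration: within two and a half percent of the largest)
- percentages count the whole charge, also what has not yet gone in

* [ring] (only what is free in solution) at the end for north, south, north-east, north-west, in this order
* the course of these numbers from the first flask to the last (falls all the way / hardly changes / falls, then rises / rises, then falls / rises all the way)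

Late in a flask, at 90.0 min with the feed over, I first read the two earlier runs by the bench rule that ring follows c(activator) in proportion. Going from winter to spring raised c(activator) by a factor of 6.90, so the rule promised spring 143% of the charge, more than the charge holds. Spring read 46.8% against winter's 20.7%, a factor of 2.26, and this was where the rule stopped working.

I therefore replaced the proportion with a measure of how far it held: the apparent order of counted ring in activator, that is, the change of ln(ring) per change of ln c(activator) between two flasks with the same feed, read at the same time. The two readings gave 0.422, a reading that carries their scatter; an order of one would have been the bench rule. With feed and time held, this order carried winter's reading to north-west as 44.0% of the charge at 90.0 min. With an order above zero I committed to a rise of counted ring; the readings count idle adduct with ring, so they left the free part open.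

The forecast gave 0.021 M, 0.031 M, 0.038 M and 0.036 M, with the course rises, then falls, and it warned: “Free ring therefore rests on an assumption, not a measurement”.

The flasks gave 0.0212 M, 0.0320 M, 0.0363 M and 0.0367 M of free ring, so the course rises all the way.

starting material + activator → activated form (k = 25.0 /M/h); activated form → ring (k = 2.10 /h); starting material + activated form → open dimer (k = 60.0 /M/h); activator + ring ⇌ idle adduct, settled at all times (K = 12.0 /M); 2 activator → homo dimer (k = 1.60 /M/h) At 3.00 h, north-west held 27.4% as idle adduct within 64.1% of counted ring. The order 0.422 had put north-west at 44.0% for 1.50 h, where north-west stood at 45.5% counted. Carried from winter to south, the same order gives 24.1% for 1.50 h, and south stood at 25.5%.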